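**Retrosynthetic overview**

1. The strategy rests on ring A: a phloroglucinol nucleus in which C8 carries the (R)-lavandulyl chain between the oxygens on C7 and C8a (the future O1), with the third oxygen on C5 para to C8. This is the pattern produced when a silyl ynol ether inserts into a vinylketene.
2. Ring C is cut at O1–C2 (6-endo opening of a (2R,3S)-chalcone oxirane by the C8a hydroxyl, which sets trans C2/C3) and at C4–C4a (acylation of ortho-lithiated ring A by a ring B cinnamoyl N-methoxy-N-methylamide).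
3. Ring A is cut at C8–C8a, C6–C7 and C4a–C8a into 3-(methoxymethoxy)cyclobutenone and a triisopropylsilyl ynol ether. The ynol ether comes from (R)-carvone by oxidative ring cleavage, Wittig olefination and Kowalski homologation; carvone supplies the lavandulyl stereocenter.
4. Ring order: ring A (benzannulation), then ring C (oxirane opening); ring B is bought as 2,4-dihydroxybenzaldehyde. The three ring A oxygens stay distinct to the end (C8a free, then 1-ethoxyethyl; C5 MOM; C7 TIPS), which decides C8 against C6.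

Key step: step 7

Remarks: "lavandulyl" stands for (2R)-5-methyl-2-(prop-1-en-2-yl)hex-4-en-1-yl. The 1-ethoxyethyl acetal carbon carried from step 8 to step 13 forms as both epimers and is left undefined in the SMILES; the group is removed in step 13, so this has no consequence. Cyclobutane-1,3-dione is taken as a purchasable compound.

**Route**

Step 1
Reactants: 1 (R)-carvone
Product: 2 (1R,4R,6R)-1-methyl-4-(prop-1-en-2-yl)-7-oxabicyclo[4.1.0]heptan-2-one
Conditions: 35% H2O2, NaOH (cat.), MeOH, 0 °C
Reagents that add atoms: hydrogen peroxide, OO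
Why: Weitz–Scheffer nucleophilic epoxidation reacts only at the electron-poor enone alkene and not at the isopropenyl group, and hydroperoxide should add anti to the C5 substituent so that the oxirane forms trans to it (both new centers are erased in step 2).

Step 2
Reactants: 2 (1R,4R,6R)-1-methyl-4-(prop-1-en-2-yl)-7-oxabicyclo[4.1.0]heptan-2-one
Product: 5 (3R)-5-oxo-3-(prop-1-en-2-yl)pentanoic acid, via keto diol 3 (not isolated), via diketo aldehyde 4 (not isolated)
Conditions: H5IO6 (2.5 equiv), THF/H2O, 0 °C to rt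
Reagents that add atoms: water, O; orthoperiodic acid, O[I](O)(O)(O)(O)=O
Why: The acidic periodate solution should hydrolyse the oxirane to keto diol 3 and then cleave first the diol and then the 1,2-diketone of 4 (Malaprade oxidation), which excises the methyl-bearing carbon as acetic acid and leaves the untouched carvone stereocenter between an aldehyde arm and a carboxylic acid arm.

Step 3
Reactants: 5 (3R)-5-oxo-3-(prop-1-en-2-yl)pentanoic acid
Product: 6 (3R)-6-methyl-3-(prop-1-en-2-yl)hept-5-enoic acid
Conditions: i-PrPPh3I (2.5 equiv), n-BuLi (2.5 equiv), THF, 0 °C; then 5, −78 °C to rt; aq. HCl work-up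
Reagents that add atoms: isopropyltriphenylphosphonium iodide, CC(C)[P+](c1ccccc1)(c1ccccc1)c1ccccc1.[I-]
Why: Wittig olefination with the unstabilised isopropylidene ylide, used in excess so that one equivalent is spent on the carboxylic acid (5 also reacts through its ring-chain lactol tautomer), should convert the aldehyde into the trisubstituted alkene, and the stereocenter, β to both carbonyl groups, cannot epimerise.

Step 4
Reactants: 6 (3R)-6-methyl-3-(prop-1-en-2-yl)hept-5-enoic acid
Product: 7 methyl (3R)-6-methyl-3-(prop-1-en-2-yl)hept-5-enoate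
Conditions: MeI, K2CO3, DMF, rt
Reagents that add atoms: iodomethane, CI
Why: SN2 O-alkylation of the carboxylate gives the ester needed for the homologation without acid that could touch the two alkenes.

Step 5
Reactants: 7 methyl (3R)-6-methyl-3-(prop-1-en-2-yl)hept-5-enoate
Product: 10 triisopropyl{[(4R)-7-methyl-4-(prop-1-en-2-yl)oct-6-en-1-yn-1-yl]oxy}silane, via dibromo enolate 8 (not isolated), via lithium ynolate 9 (not isolated)
Conditions: CH2Br2, lithium 2,2,6,6-tetramethylpiperidide, THF, −78 °C; LiN(SiMe3)2; n-BuLi, −78 °C to rt; i-Pr3SiCl, 0 °C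
Reagents that add atoms: dibromomethane, BrCBr; chlorotriisopropylsilane, CC(C)[Si](Cl)(C(C)C)C(C)C
Why: Kowalski ester homologation: acylation of dibromomethyllithium gives the dibromo ketone enolate 8, bromine–lithium exchange triggers the carbenoid 1,2-shift to ynolate 9, and the bulky silyl chloride should trap it on oxygen to give the silyl ynol ether, the stereocenter lying β to the reacting carbonyl carbon and staying untouched.

Step 6
Reactants: 11 cyclobutane-1,3-dione
Product: 12 3-(methoxymethoxy)cyclobut-2-en-1-one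
Conditions: MOMCl, i-Pr2NEt, CH2Cl2, 0 °C
Reagents that add atoms: chloromethyl methyl ether, COCCl
Why: The dione is a strongly acidic vinylogous acid whose ammonium enolate should be alkylated on oxygen by the hard chloromethyl ether, giving the vinylogous ester (enol ether formation).

Step 7
Reactants: 10 triisopropyl{[(4R)-7-methyl-4-(prop-1-en-2-yl)oct-6-en-1-yn-1-yl]oxy}silane; 12 3-(methoxymethoxy)cyclobut-2-en-1-one
Product: 17 5-(methoxymethoxy)-2-[(R)-lavandulyl]-3-[(triisopropylsilyl)oxy]phenol, via vinylketene 13 (not isolated), via vinylcyclobutenone 14 (not isolated), via dienylketene 15 (not isolated), via cyclohexadienone 16 (not isolated)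
Conditions: 12 (1.5 equiv), toluene, 80 °C then 110 °C
Reagents that add atoms: none
Why: Heating should open 12 by four-electron conrotatory electrocyclic cleavage to vinylketene 13, whose ketene C=C adds the electron-rich alkyne 10 in a [2+2] cycloaddition to give vinylcyclobutenone 14; a second four-electron opening gives dienylketene 15, which closes by six-electron disrotatory electrocyclisation to cyclohexadienone 16 and tautomerises to phenol 17. The closest known reaction type is the thermal benzannulation of cyclobutenones with siloxyalkynes (Danheiser benzannulation), applied here to a cyclobutenone bearing a 3-alkoxy group. Ring A is the only ring closed: C8–C8a and C6–C7 form in the [2+2] step and the ring-closing bond C4a–C8a forms in the 6π electrocyclisation. No stereocenter is created (the sp3 carbon of 14 is lost on aromatisation), and the lavandulyl center, β to the alkyne, is not involved. The step needs regioselective alkyne insertion, which the polarisation of the ynol ether secures: its nucleophilic chain-bearing carbon bonds to the electrophilic ketene carbonyl carbon, so the chain ends between the new free hydroxyl (C8a) and the silyloxy group (C7) with the MOM ether para to it (C5). Strain release drives the first opening and aromatisation the last step, and the three oxygens emerge with three different substituents.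

Step 8
Reactants: 17 5-(methoxymethoxy)-2-[(R)-lavandulyl]-3-[(triisopropylsilyl)oxy]phenol
Product: 18 1-(1-ethoxyethoxy)-5-(methoxymethoxy)-2-[(R)-lavandulyl]-3-[(triisopropylsilyl)oxy]benzene
Conditions: ethyl vinyl ether, pyridinium p-toluenesulfonate (cat.), CH2Cl2, rt
Reagents that add atoms: ethyl vinyl ether, C=COCC
Why: Acid-catalysed addition of the phenol to the enol ether (acetal protection) caps the C8a hydroxyl with a group that both directs ortho-lithiation and is far more acid-labile than the MOM ether on C5, so the two oxygens flanking C4a remain distinguishable.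

Step 9
Reactants: 19 2,4-dihydroxybenzaldehyde
Product: 20 2,4-bis(methoxymethoxy)benzaldehyde
Conditions: NaH, MOMCl, DMF, 0 °C to rt
Reagents that add atoms: chloromethyl methyl ether, COCCl
Why: Williamson-type O-alkylation of the bis-phenoxide, the strong base being needed to break the hydrogen bond of the ortho hydroxyl to the aldehyde.

Step 10
Reactants: 20 2,4-bis(methoxymethoxy)benzaldehyde
Product: 21 (E)-3-[2,4-bis(methoxymethoxy)phenyl]-N-methoxy-N-methylprop-2-enamide
Conditions: (EtO)2P(O)CH2C(O)N(OMe)Me, NaH, THF, 0 °C to rt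
Reagents that add atoms: diethyl {2-[methoxy(methyl)amino]-2-oxoethyl}phosphonate, CCOP(=O)(CC(=O)N(C)OC)OCC
Why: Horner–Wadsworth–Emmons olefination with the amide-stabilised phosphonate should give the (E)-alkene.

Step 11
Reactants: 18 1-(1-ethoxyethoxy)-5-(methoxymethoxy)-2-[(R)-lavandulyl]-3-[(triisopropylsilyl)oxy]benzene; 21 (E)-3-[2,4-bis(methoxymethoxy)phenyl]-N-methoxy-N-methylprop-2-enamide
Product: 24 (E)-3-[2,4-bis(methoxymethoxy)phenyl]-1-{2-(1-ethoxyethoxy)-6-(methoxymethoxy)-3-[(R)-lavandulyl]-4-[(triisopropylsilyl)oxy]phenyl}prop-2-en-1-one, via aryllithium 22 (not isolated), via lithium hemiaminal 23 (not isolated)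
Conditions: n-BuLi, THF, 0 °C; then 21, −78 °C to −20 °C; cold aq. NH4Cl
Reagents that add atoms: none
Why: Directed ortho-metalation should occur at C4a, the only ring C–H flanked by two coordinating acetal oxygens (C6–H has the bulky, non-coordinating silyl ether as neighbour), and the aryllithium should add 1,2 to the N-methoxy-N-methylamide to give a chelated adduct that releases the enone only on cold quench (Weinreb ketone synthesis), which forms the C4–C4a bond and the whole chalcone in one operation without hydroxide that would endanger the aryl silyl ether.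

Step 12
Reactants: 24 (E)-3-[2,4-bis(methoxymethoxy)phenyl]-1-{2-(1-ethoxyethoxy)-6-(methoxymethoxy)-3-[(R)-lavandulyl]-4-[(triisopropylsilyl)oxy]phenyl}prop-2-en-1-one
Product: 25 {(2R,3S)-3-[2,4-bis(methoxymethoxy)phenyl]oxiran-2-yl}{2-(1-ethoxyethoxy)-6-(methoxymethoxy)-3-[(R)-lavandulyl]-4-[(triisopropylsilyl)oxy]phenyl}methanone
Conditions: poly-L-leucine, urea–H2O2, 1,8-diazabicyclo[5.4.0]undec-7-ene, THF, rt
Reagents that add atoms: urea–hydrogen peroxide, NC(N)=O.OO
Why: Juliá–Colonna epoxidation: the helical poly-L-leucine should direct conjugate addition of hydroperoxide to the enone face that gives the (2R,3S)-oxirane, as it does for the parent chalcone, the trans geometry following from the (E)-alkene and the nucleophilic oxidant leaving the two electron-rich lavandulyl alkenes alone.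

Step 13
Reactants: 25 {(2R,3S)-3-[2,4-bis(methoxymethoxy)phenyl]oxiran-2-yl}{2-(1-ethoxyethoxy)-6-(methoxymethoxy)-3-[(R)-lavandulyl]-4-[(triisopropylsilyl)oxy]phenyl}methanone
Product: 27 (2R,3R)-2-[2,4-bis(methoxymethoxy)phenyl]-3-hydroxy-5-(methoxymethoxy)-8-[(R)-lavandulyl]-7-[(triisopropylsilyl)oxy]chroman-4-one, via hydroxy epoxide 26 (not isolated)
Conditions: pyridinium p-toluenesulfonate (0.2 equiv), i-PrOH/CH2Cl2, 0 °C to rt
Reagents that add atoms: none
Why: Mild acid-catalysed transacetalisation should remove only the 1-ethoxyethyl group, and the freed C8a hydroxyl of 26 should open the acid-activated oxirane 6-endo at the benzylic carbon with inversion (C2 becomes R) while C3 keeps its configuration, so the 2,3-trans ring C closes on the oxygen next to the lavandulyl chain because the C5 oxygen is still a MOM ether.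

Step 14
Reactants: 27 (2R,3R)-2-[2,4-bis(methoxymethoxy)phenyl]-3-hydroxy-5-(methoxymethoxy)-8-[(R)-lavandulyl]-7-[(triisopropylsilyl)oxy]chroman-4-one
Product: 28 (2R,3R)-2-(2,4-dihydroxyphenyl)-3,5-dihydroxy-8-[(R)-lavandulyl]-7-[(triisopropylsilyl)oxy]chroman-4-one
Conditions: 3 M aq. HCl/MeOH, 45 °C
Reagents that add atoms: none
Why: Acid-catalysed acetal methanolysis should cleave the three MOM ethers, while the more acid-stable aryl silyl ether is expected to stay on C7 and so keep a free hydroxyl away from the acid-sensitive isopropenyl group of the neighbouring chain (no chroman formation).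

Step 15
Reactants: 28 (2R,3R)-2-(2,4-dihydroxyphenyl)-3,5-dihydroxy-8-[(R)-lavandulyl]-7-[(triisopropylsilyl)oxy]chroman-4-one
Product: 29 kushenol X
Conditions: Bu4NF, AcOH (1:1), THF, 0 °C
Reagents that add atoms: none
Why: Fluoride-induced cleavage of the aryl silyl ether, buffered with acetic acid so that the base-sensitive flavanonol (C3 epimerisation, ring opening) never meets a free phenoxide, should release the C7 hydroxyl and give the target with all three stereocenters untouched.

**Compound list**

1 | (R)-carvone | C=C(C)[C@@H]1CC=C(C)C(=O)C1 | starting material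
2 | (1R,4R,6R)-1-methyl-4-(prop-1-en-2-yl)-7-oxabicyclo[4.1.0]heptan-2-one | C=C(C)[C@@H]1C[C@H]2O[C@@]2(C)C(=O)C1 | intermediate
3 | (2R,3S,5R)-2,3-dihydroxy-2-methyl-5-(prop-1-en-2-yl)cyclohexan-1-one (keto diol, not isolated) | C=C(C)[C@@H]1C[C@H](O)[C@@](C)(O)C(=O)C1 | intermediate
4 | (3R)-5,6-dioxo-3-(prop-1-en-2-yl)heptanal (diketo aldehyde, not isolated) | C=C(C)[C@@H](CC(=O)C(C)=O)CC=O | intermediate
5 | (3R)-5-oxo-3-(prop-1-en-2-yl)pentanoic acid | C=C(C)[C@@H](CC(=O)O)CC=O | intermediate
6 | (3R)-6-methyl-3-(prop-1-en-2-yl)hept-5-enoic acid | C=C(C)[C@H](CC=C(C)C)CC(=O)O | intermediate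
7 | methyl (3R)-6-methyl-3-(prop-1-en-2-yl)hept-5-enoate | C=C(C)[C@H](CC=C(C)C)CC(=O)OC | intermediate
8 | lithium (4R)-1,1-dibromo-7-methyl-4-(prop-1-en-2-yl)octa-1,6-dien-2-olate (dibromo enolate, not isolated) | C=C(C)[C@H](CC=C(C)C)CC([O-])=C(Br)Br.[Li+] | intermediate
9 | lithium (4R)-7-methyl-4-(prop-1-en-2-yl)oct-6-en-1-yn-1-olate (lithium ynolate, not isolated) | C=C(C)[C@H](CC=C(C)C)CC#C[O-].[Li+] | intermediate
10 | triisopropyl{[(4R)-7-methyl-4-(prop-1-en-2-yl)oct-6-en-1-yn-1-yl]oxy}silane | C=C(C)[C@H](CC=C(C)C)CC#CO[Si](C(C)C)(C(C)C)C(C)C | intermediate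
11 | cyclobutane-1,3-dione | O=C1CC(=O)C1 | starting material
12 | 3-(methoxymethoxy)cyclobut-2-en-1-one | O=C1C=C(OCOC)C1 | intermediate
13 | 3-(methoxymethoxy)buta-1,3-dien-1-one (vinylketene, not isolated) | C=C(OCOC)C=C=O | intermediate
14 | 4-[1-(methoxymethoxy)ethenyl]-2-[(2R)-5-methyl-2-(prop-1-en-2-yl)hex-4-en-1-yl]-3-[(triisopropylsilyl)oxy]cyclobut-2-en-1-one (vinylcyclobutenone, both C4 epimers, not isolated) | C=C(C)[C@H](CC=C(C)C)CC1=C(O[Si](C(C)C)(C(C)C)C(C)C)C(C(=C)OCOC)C1=O | intermediate
15 | 5-(methoxymethoxy)-2-[(2R)-5-methyl-2-(prop-1-en-2-yl)hex-4-en-1-yl]-3-[(triisopropylsilyl)oxy]hexa-1,3,5-trien-1-one (dienylketene, ketene and vinyl termini cis, not isolated) | C=C(C)[C@H](CC=C(C)C)CC(=C=O)/C(O[Si](C(C)C)(C(C)C)C(C)C)=C\C(=C)OCOC | intermediate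
16 | 5-(methoxymethoxy)-2-[(2R)-5-methyl-2-(prop-1-en-2-yl)hex-4-en-1-yl]-3-[(triisopropylsilyl)oxy]cyclohexa-2,4-dien-1-one (not isolated) | C=C(C)[C@H](CC=C(C)C)CC1=C(O[Si](C(C)C)(C(C)C)C(C)C)C=C(OCOC)CC1=O | intermediate
17 | 5-(methoxymethoxy)-2-[(2R)-5-methyl-2-(prop-1-en-2-yl)hex-4-en-1-yl]-3-[(triisopropylsilyl)oxy]phenol | C=C(C)[C@H](CC=C(C)C)Cc1c(O)cc(OCOC)cc1O[Si](C(C)C)(C(C)C)C(C)C | intermediate
18 | 1-(1-ethoxyethoxy)-5-(methoxymethoxy)-2-[(2R)-5-methyl-2-(prop-1-en-2-yl)hex-4-en-1-yl]-3-[(triisopropylsilyl)oxy]benzene (both acetal epimers) | C=C(C)[C@H](CC=C(C)C)Cc1c(OC(C)OCC)cc(OCOC)cc1O[Si](C(C)C)(C(C)C)C(C)C | intermediate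
19 | 2,4-dihydroxybenzaldehyde | O=Cc1ccc(O)cc1O | starting material
20 | 2,4-bis(methoxymethoxy)benzaldehyde | O=Cc1ccc(OCOC)cc1OCOC | intermediate
21 | (E)-3-[2,4-bis(methoxymethoxy)phenyl]-N-methoxy-N-methylprop-2-enamide | CON(C)C(=O)/C=C/c1ccc(OCOC)cc1OCOC | intermediate
22 | {2-(1-ethoxyethoxy)-6-(methoxymethoxy)-3-[(2R)-5-methyl-2-(prop-1-en-2-yl)hex-4-en-1-yl]-4-[(triisopropylsilyl)oxy]phenyl}lithium (aryllithium, not isolated) | C=C(C)[C@H](CC=C(C)C)Cc1c(OC(C)OCC)c([Li])c(OCOC)cc1O[Si](C(C)C)(C(C)C)C(C)C | intermediate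
23 | lithium (E)-3-[2,4-bis(methoxymethoxy)phenyl]-1-{2-(1-ethoxyethoxy)-6-(methoxymethoxy)-3-[(2R)-5-methyl-2-(prop-1-en-2-yl)hex-4-en-1-yl]-4-[(triisopropylsilyl)oxy]phenyl}-1-[methoxy(methyl)amino]prop-2-en-1-olate (lithium hemiaminal, not isolated) | C=C(C)[C@H](CC=C(C)C)Cc1c(OC(C)OCC)c(C(O[Li])(N(C)OC)/C=C/c2ccc(OCOC)cc2OCOC)c(OCOC)cc1O[Si](C(C)C)(C(C)C)C(C)C | intermediate
24 | (E)-3-[2,4-bis(methoxymethoxy)phenyl]-1-{2-(1-ethoxyethoxy)-6-(methoxymethoxy)-3-[(2R)-5-methyl-2-(prop-1-en-2-yl)hex-4-en-1-yl]-4-[(triisopropylsilyl)oxy]phenyl}prop-2-en-1-one | C=C(C)[C@H](CC=C(C)C)Cc1c(OC(C)OCC)c(C(=O)/C=C/c2ccc(OCOC)cc2OCOC)c(OCOC)cc1O[Si](C(C)C)(C(C)C)C(C)C | intermediate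
25 | {(2R,3S)-3-[2,4-bis(methoxymethoxy)phenyl]oxiran-2-yl}{2-(1-ethoxyethoxy)-6-(methoxymethoxy)-3-[(2R)-5-methyl-2-(prop-1-en-2-yl)hex-4-en-1-yl]-4-[(triisopropylsilyl)oxy]phenyl}methanone | C=C(C)[C@H](CC=C(C)C)Cc1c(OC(C)OCC)c(C(=O)[C@@H]2O[C@H]2c3ccc(OCOC)cc3OCOC)c(OCOC)cc1O[Si](C(C)C)(C(C)C)C(C)C | intermediate
26 | {(2R,3S)-3-[2,4-bis(methoxymethoxy)phenyl]oxiran-2-yl}{2-hydroxy-6-(methoxymethoxy)-3-[(2R)-5-methyl-2-(prop-1-en-2-yl)hex-4-en-1-yl]-4-[(triisopropylsilyl)oxy]phenyl}methanone (hydroxy epoxide, not isolated) | C=C(C)[C@H](CC=C(C)C)Cc1c(O)c(C(=O)[C@@H]2O[C@H]2c3ccc(OCOC)cc3OCOC)c(OCOC)cc1O[Si](C(C)C)(C(C)C)C(C)C | intermediate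
27 | (2R,3R)-2-[2,4-bis(methoxymethoxy)phenyl]-3-hydroxy-5-(methoxymethoxy)-8-[(2R)-5-methyl-2-(prop-1-en-2-yl)hex-4-en-1-yl]-7-[(triisopropylsilyl)oxy]chroman-4-one | C=C(C)[C@H](CC=C(C)C)Cc1c(O[Si](C(C)C)(C(C)C)C(C)C)cc(OCOC)c2c1O[C@H](c1ccc(OCOC)cc1OCOC)[C@@H](O)C2=O | intermediate
28 | (2R,3R)-2-(2,4-dihydroxyphenyl)-3,5-dihydroxy-8-[(2R)-5-methyl-2-(prop-1-en-2-yl)hex-4-en-1-yl]-7-[(triisopropylsilyl)oxy]chroman-4-one | C=C(C)[C@H](CC=C(C)C)Cc1c(O[Si](C(C)C)(C(C)C)C(C)C)cc(O)c2c1O[C@H](c1ccc(O)cc1O)[C@@H](O)C2=O | intermediate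
29 | kushenol X, (2R,3R)-2-(2,4-dihydroxyphenyl)-3,5,7-trihydroxy-8-[(2R)-5-methyl-2-(prop-1-en-2-yl)hex-4-en-1-yl]chroman-4-one | C=C(C)[C@H](CC=C(C)C)Cc1c(O)cc(O)c2c1O[C@H](c1ccc(O)cc1O)[C@@H](O)C2=O | target

**Step count and risks**

Total step count: 15. Longest linear sequence: 12 steps (steps 1–5, 7, 8, 11–15).

The three steps most likely to fail:

1. Step 7. The 3-alkoxy group makes the cyclobutenone a vinylogous ester, so thermal ring opening may be slow compared with decomposition or self-reaction of the vinylketene, and the product phenol may be acylated by the ketene. Fallback: the same vinylketene 13 is generated photochemically at room temperature. It sets out from 10. Commercial butane-2,3-dione is converted into its mono MOM enol ether, 3-(methoxymethoxy)but-3-en-2-one F1 (KN(SiMe3)2, MOMCl, THF, −78 °C). The lithium enolate of F1 is trifluoroacetylated (LiN(SiMe3)2; CF3CO2CH2CF3) to 1,1,1-trifluoro-5-(methoxymethoxy)hex-5-ene-2,4-dione F2, and deacylative diazo transfer (MsN3, Et3N, H2O, MeCN) gives 1-diazo-3-(methoxymethoxy)but-3-en-2-one F3. Irradiation of F3 with 10 (CH2Cl2, 300 nm, rt) should give 13 by photochemical Wolff rearrangement and then 14; brief heating in toluene would complete the sequence through 15 and 16, and the route is rejoined at 17.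

2. Step 12. The carbonyl group is flanked by two ortho substituents, so turnover on the polypeptide may be slow and facial selectivity poor, giving a mixture of oxirane diastereomers. Fallback: the oxirane is built by C–C bond formation and ring closure in place of alkene oxidation. It sets out from 18, which is lithiated as in step 11 to 22 and acylated with 2-chloro-N-methoxy-N-methylacetamide to give the chloromethyl ketone, 2-chloro-1-{2-(1-ethoxyethoxy)-6-(methoxymethoxy)-3-[(R)-lavandulyl]-4-[(triisopropylsilyl)oxy]phenyl}ethan-1-one F4. An asymmetric Darzens condensation of F4 with aldehyde 20 under a cinchona-derived quaternary ammonium phase-transfer catalyst (LiOH·H2O, Bu2O, 4 °C; the cinchoninium or the cinchonidinium series, whichever gives the (2R,3S) oxirane) would give the trans-epoxy ketone and rejoin the route at 25.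

3. Step 13. The oxirane, benzylic to a very electron-rich ring, may be opened by the solvent or at the α-carbon before the phenol closes ring C, the configuration at C2 may erode through a benzylic cation, and the C5 MOM group may be lost early, which would blur the distinction between C8 and C6. Fallback: oxirane opening and ring closure are separated through a thioether. It sets out from 25, which is treated with benzyl mercaptan and a substoichiometric Lewis acid (BnSH, SnCl4, CH2Cl2, −30 °C). This opens the oxirane at the benzylic carbon and removes the 1-ethoxyethyl group, giving (2S)-3-(benzylsulfanyl)-3-[2,4-bis(methoxymethoxy)phenyl]-2-hydroxy-1-{2-hydroxy-6-(methoxymethoxy)-3-[(R)-lavandulyl]-4-[(triisopropylsilyl)oxy]phenyl}propan-1-one F5 as both epimers at the sulfur-bearing carbon; the hydroxyl-bearing carbon keeps its configuration, and its descriptor changes only because sulfur raises the priority of the neighbouring carbon. The thiophile AgBF4 with 2,6-di-tert-butylpyridine (CH2Cl2, 0 °C) then ionises the C–S bond, and the C8a hydroxyl should capture the benzylic cation to give the thermodynamically preferred 2,3-trans ring, rejoining the route at 27.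

**Further compounds**

F1 | step 7 | 3-(methoxymethoxy)but-3-en-2-one | CC(=O)C(=C)OCOC
F2 | step 7 | 1,1,1-trifluoro-5-(methoxymethoxy)hex-5-ene-2,4-dione | C=C(OCOC)C(=O)CC(=O)C(F)(F)F
F3 | step 7 | 1-diazo-3-(methoxymethoxy)but-3-en-2-one | C=C(OCOC)C(=O)C=[N+]=[N-]
F4 | step 12 | 2-chloro-1-{2-(1-ethoxyethoxy)-6-(methoxymethoxy)-3-[(2R)-5-methyl-2-(prop-1-en-2-yl)hex-4-en-1-yl]-4-[(triisopropylsilyl)oxy]phenyl}ethan-1-one | C=C(C)[C@H](CC=C(C)C)Cc1c(OC(C)OCC)c(C(=O)CCl)c(OCOC)cc1O[Si](C(C)C)(C(C)C)C(C)C
F5 | step 13 | (2S)-3-(benzylsulfanyl)-3-[2,4-bis(methoxymethoxy)phenyl]-2-hydroxy-1-{2-hydroxy-6-(methoxymethoxy)-3-[(2R)-5-methyl-2-(prop-1-en-2-yl)hex-4-en-1-yl]-4-[(triisopropylsilyl)oxy]phenyl}propan-1-one (both C3 epimers) | C=C(C)[C@H](CC=C(C)C)Cc1c(O)c(C(=O)[C@H](O)C(SCc2ccccc2)c3ccc(OCOC)cc3OCOC)c(OCOC)cc1O[Si](C(C)C)(C(C)C)C(C)C
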